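**Plan**
Cuts: first the palmitate C–O bond, then the MOM and silyl groups. Ring A is then taken apart at C1–C2, C2–C3, C4–C5 and C5–C6. Behind that lie the C6–O(ring B) enol ether bond, the C1–CH2OH bond and the diazo group on C2.
Enabling feature: in ring A the free C5–OH is meta to the C3–OMe with C4–H between them, which maps onto a ketene carbonyl carbon plus HC≡C–OMe. The neighbours C1 (CH2O) and C6 (O–ring B) map onto the C=C of a vinylketene, and C2–H onto its α carbon.
Forward: ring B is bought intact and protected once. Its phenoxide is joined to the future C6 by vinylic substitution on a dibromoenone, C1 gets its CH2OH by Stille coupling, and diazo transfer to the methyl ketone supplies C2.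
Ring A is the only ring made. Photochemical Wolff rearrangement of the diazoketone in the presence of methoxyacetylene, followed by heating, fixes all six positions through connectivity alone.
Endgame: one acid step frees the three hydroxyl groups, and a lipase then acylates only the primary alcohol.
Stereochemistry: the target has no stereocentre. Only the enol ether geometry (aryloxy trans to acyl) matters; it is set under thermodynamic control in step 3 and kept by the retentive coupling.

Key step: step 8

Remark: ring A is numbered C1 (CH2O), C2–H, C3 (OMe), C4–H, C5 (OH), C6 (O–ring B). "Ar" means the 2-(methoxycarbonyl)-3-(methoxymethoxy)-5-methylphenyl group of ring B. All starting materials are assumed to be purchasable.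

**Step 1**
Reactants: 1 methyl 2,6-dihydroxy-4-methylbenzoate
Product: 2 methyl 2-hydroxy-6-(methoxymethoxy)-4-methylbenzoate
Conditions: MOMCl (1.05 equiv), i-Pr2NEt, CH2Cl2, 0 °C to rt
Reagents that add atoms: chloromethyl methyl ether (MOMCl), COCCl
Why: This is O-alkylation to a MOM ether, and one equivalent should cap the symmetric resorcinol once because the remaining OH stays hydrogen-bonded to the ester carbonyl and reacts more slowly.

**Step 2**
Reactants: 3 but-3-yn-2-one
Product: 4 (E)-3,4-dibromobut-3-en-2-one
Conditions: Br2 (1.0 equiv), CH2Cl2, 0 °C to rt, dark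
Reagents that add atoms: bromine, BrBr
Why: Anti addition of bromine to an acceptor alkyne (alkyne dibromination, as practised on propiolates) should give the trans dibromide, which carries a β leaving group and an α coupling handle, and its geometry is not critical because step 3 is stereoconvergent.

**Step 3**
Reactants: 2 methyl 2-hydroxy-6-(methoxymethoxy)-4-methylbenzoate; 4 (E)-3,4-dibromobut-3-en-2-one
Product: 5 methyl 2-{[(1Z)-2-bromo-3-oxobut-1-en-1-yl]oxy}-6-(methoxymethoxy)-4-methylbenzoate
Conditions: K2CO3, MeCN, 0 °C to rt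
Reagents that add atoms: none
Why: In this nucleophilic vinylic substitution by addition–elimination the phenoxide adds to the β carbon and the α-bromo enolate expels only the β bromide, while bond rotation in the enolate and reversible re-addition of phenoxide should funnel the product to the more stable isomer with the aryloxy group trans to the acetyl group.

**Step 4**
Reactants: 5 methyl 2-{[(1Z)-2-bromo-3-oxobut-1-en-1-yl]oxy}-6-(methoxymethoxy)-4-methylbenzoate; 6 (tributylstannyl)methanol
Product: 7 methyl 2-{[(1E)-2-(hydroxymethyl)-3-oxobut-1-en-1-yl]oxy}-6-(methoxymethoxy)-4-methylbenzoate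
Conditions: Pd(PPh3)4 (5 mol %), CuI (10 mol %), 1,4-dioxane, 80 °C
Reagents that add atoms: none
Why: In this Stille hydroxymethylation zerovalent palladium inserts into the activated α-bromoenone C–Br bond with retention of geometry and the CH2OH group transfers from tin in preference to butyl, as known for α-haloenones and 2-halo-3-alkoxyacrylates.

**Step 5**
Reactants: 7 methyl 2-{[(1E)-2-(hydroxymethyl)-3-oxobut-1-en-1-yl]oxy}-6-(methoxymethoxy)-4-methylbenzoate
Product: 8 methyl 2-{[(1E)-2-({[tert-butyl(dimethyl)silyl]oxy}methyl)-3-oxobut-1-en-1-yl]oxy}-6-(methoxymethoxy)-4-methylbenzoate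
Conditions: TBSOTf (1.1 equiv), 2,6-lutidine, CH2Cl2, −78 °C
Reagents that add atoms: tert-butyldimethylsilyl triflate (TBSOTf), CC(C)(C)[Si](C)(C)OS(=O)(=O)C(F)(F)F
Why: This is silyl ether formation at a primary alcohol, and the triflate with a hindered base is chosen because nucleophilic amines such as imidazole or DMAP could displace the aryloxide from this vinylogous aryl ester.

**Step 6**
Reactants: 8 methyl 2-{[(1E)-2-({[tert-butyl(dimethyl)silyl]oxy}methyl)-3-oxobut-1-en-1-yl]oxy}-6-(methoxymethoxy)-4-methylbenzoate
Product: 10 methyl 2-{[(1E)-4-diazo-2-({[tert-butyl(dimethyl)silyl]oxy}methyl)-3-oxobut-1-en-1-yl]oxy}-6-(methoxymethoxy)-4-methylbenzoate, via trifluoroacetyl diketone 9 (not isolated)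
Conditions: LiN(SiMe3)2, THF, −78 °C; CF3CO2CH2CF3; cold dilute HCl wash; then MsN3, Et3N, H2O (1 equiv), MeCN, rt
Reagents that add atoms: methanesulfonyl azide, CS(=O)(=O)N=[N+]=[N-]; 2,2,2-trifluoroethyl trifluoroacetate, FC(F)(F)COC(=O)C(F)(F)F (its CF3CO group stays only in 9)
Why: In this detrifluoroacetylative (Regitz-type) diazo transfer the kinetic methyl enolate is trifluoroacetylated and the activated diketone takes N2 from the azide and sheds CF3CO, which is the standard entry to α,β-unsaturated α′-diazoketones and avoids both diazomethane and hydrolysis of an acrylate ester next to the ring B ester.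

**Step 7**
Reactants: 11 chloroacetaldehyde dimethyl acetal
Product: 13 methoxyacetylene, via sodium methoxyacetylide 12 (not isolated)
Conditions: NaNH2 (3 equiv), liq. NH3, −33 °C; NH3 evaporated; brine, −70 °C to rt; distilled into cold ClCH2CH2Cl
Reagents that add atoms: sodium amide, [Na+].[NH2-] (sodium stays only in 12)
Why: This is the classical alkoxyacetylene synthesis by double elimination (loss of MeOH, then HCl) from a haloacetal, and the third equivalent of amide stores the alkyne as its acetylide until the cold aqueous quench.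

**Step 8**
Reactants: 10 methyl 2-{[(1E)-4-diazo-2-({[tert-butyl(dimethyl)silyl]oxy}methyl)-3-oxobut-1-en-1-yl]oxy}-6-(methoxymethoxy)-4-methylbenzoate; 13 methoxyacetylene
Product: 18 methyl 2-[2-({[tert-butyl(dimethyl)silyl]oxy}methyl)-6-hydroxy-4-methoxyphenoxy]-6-(methoxymethoxy)-4-methylbenzoate, via aryloxy vinylketene 14 (not isolated), via 4-alkenyl-3-methoxycyclobutenone 15 (not isolated), via dienylketene 16 (not isolated), via cyclohexa-2,4-dienone tautomer 17 (not isolated)
Conditions: 13 (4 equiv), degassed ClCH2CH2Cl, hν (254 nm, low-pressure Hg lamps, quartz vessel, cold-finger condenser), 5–10 °C; then sealed tube, 80 °C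
Reagents that add atoms: none
Why: Light expels N2 from 10 and the alkenyl group shifts from the carbonyl carbon to the former diazo carbon (photochemical Wolff rearrangement, new bond C1–C2), giving vinylketene 14 whose carbonyl carbon is the future C5. Ynol ether 13 then adds across the ketene C=C in a (2+2) cycloaddition; the only selectivity required is its orientation, and the polarisation of HC≡C–OMe secures it, since the electron-rich unsubstituted carbon (C4) bonds to the electrophilic ketene carbonyl carbon and the methoxy-bearing carbon (C3) bonds to C2, which places OMe meta to the coming OH in 15. At 80 °C 15 opens reversibly by conrotatory four-electron cleavage of its C2–C5 bond, and only the dienylketene 16 that holds C1 and C4 cis on C2=C3 is drained forward. Ring A, the sole ring closed, forms by disrotatory six-electron electrocyclisation joining C6 to C5, helped by the E geometry of 10, which keeps the bulky aryloxy group outward at the closing terminus, and dienone 17 then tautomerises irreversibly to phenol 18. The closest known reaction type is the second-generation Danheiser benzannulation of α,β-unsaturated α′-diazoketones with alkoxyalkynes, including 3-heteroaryl diazoketones whose closing carbon carries the ring heteroatom; here it is applied to an acyclic β-aryloxy member of that class. No stereocentre survives (those of 15 and 17 are transient and racemic), and the excess of 13 should keep capture of 14 by the product phenol in check.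

**Step 9**
Reactants: 18 methyl 2-[2-({[tert-butyl(dimethyl)silyl]oxy}methyl)-6-hydroxy-4-methoxyphenoxy]-6-(methoxymethoxy)-4-methylbenzoate
Product: 19 methyl 2-hydroxy-6-[2-hydroxy-6-(hydroxymethyl)-4-methoxyphenoxy]-4-methylbenzoate
Conditions: 3 M aq. HCl, THF, 45 °C
Reagents that add atoms: none
Why: Acid hydrolysis should remove the aryl MOM acetal and the primary silyl ether in one operation, the aqueous medium returns any benzylic cation to the alcohol, and the hindered benzoate and the diaryl ether are inert.

**Step 10**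
Reactants: 19 methyl 2-hydroxy-6-[2-hydroxy-6-(hydroxymethyl)-4-methoxyphenoxy]-4-methylbenzoate; 20 vinyl palmitate
Product: 21 betaethrin E
Conditions: immobilised Candida antarctica lipase B, 20 (2 equiv), 2-methylbutan-2-ol, 4 Å MS, 45 °C
Reagents that add atoms: none
Why: In this lipase-catalysed irreversible transesterification with an enol ester the serine hydrolase acylates primary (including hydroxybenzyl) alcohols but not phenols, and tautomerisation of the released vinyl alcohol makes the acyl transfer one-way.

**Compound list**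
1 | methyl 2,6-dihydroxy-4-methylbenzoate | COC(=O)c1c(O)cc(C)cc1O | starting material
2 | methyl 2-hydroxy-6-(methoxymethoxy)-4-methylbenzoate | COC(=O)c1c(O)cc(C)cc1OCOC | intermediate
3 | but-3-yn-2-one | CC(=O)C#C | starting material
4 | (E)-3,4-dibromobut-3-en-2-one | CC(=O)/C(Br)=C\Br | intermediate
5 | methyl 2-{[(1Z)-2-bromo-3-oxobut-1-en-1-yl]oxy}-6-(methoxymethoxy)-4-methylbenzoate (aryloxy trans to acetyl) | CC(=O)/C(Br)=C/Oc1cc(C)cc(OCOC)c1C(=O)OC | intermediate
6 | (tributylstannyl)methanol | CCCC[Sn](CCCC)(CCCC)CO | starting material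
7 | methyl 2-{[(1E)-2-(hydroxymethyl)-3-oxobut-1-en-1-yl]oxy}-6-(methoxymethoxy)-4-methylbenzoate | CC(=O)/C(CO)=C/Oc1cc(C)cc(OCOC)c1C(=O)OC | intermediate
8 | methyl 2-{[(1E)-2-({[tert-butyl(dimethyl)silyl]oxy}methyl)-3-oxobut-1-en-1-yl]oxy}-6-(methoxymethoxy)-4-methylbenzoate | CC(=O)/C(CO[Si](C)(C)C(C)(C)C)=C/Oc1cc(C)cc(OCOC)c1C(=O)OC | intermediate
9 | methyl 2-{[(1E)-2-({[tert-butyl(dimethyl)silyl]oxy}methyl)-6,6,6-trifluoro-3,5-dioxohex-1-en-1-yl]oxy}-6-(methoxymethoxy)-4-methylbenzoate | O=C(CC(=O)/C(CO[Si](C)(C)C(C)(C)C)=C/Oc1cc(C)cc(OCOC)c1C(=O)OC)C(F)(F)F | intermediate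
10 | methyl 2-{[(1E)-4-diazo-2-({[tert-butyl(dimethyl)silyl]oxy}methyl)-3-oxobut-1-en-1-yl]oxy}-6-(methoxymethoxy)-4-methylbenzoate | [N-]=[N+]=CC(=O)/C(CO[Si](C)(C)C(C)(C)C)=C/Oc1cc(C)cc(OCOC)c1C(=O)OC | intermediate
11 | chloroacetaldehyde dimethyl acetal | COC(CCl)OC | starting material
12 | sodium methoxyacetylide | [Na+].[C-]#COC | intermediate
13 | methoxyacetylene | C#COC | intermediate
14 | vinylketene O=C=CH–C(CH2OTBS)=CH–OAr, aryloxy trans to the ketene CH | O=C=C/C(CO[Si](C)(C)C(C)(C)C)=C/Oc1cc(C)cc(OCOC)c1C(=O)OC | intermediate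
15 | racemic 4-[1-aryloxy-3-(tert-butyldimethylsilyloxy)prop-1-en-2-yl]-3-methoxycyclobut-2-en-1-one, aryloxy trans to the ring carbon | COC1=CC(=O)C1/C(CO[Si](C)(C)C(C)(C)C)=C/Oc1cc(C)cc(OCOC)c1C(=O)OC | intermediate
16 | dienylketene O=C=CH–C(OMe)=CH–C(CH2OTBS)=CH–OAr, C4 and C1 cis on C2=C3, aryloxy trans to C2 | O=C=C/C(OC)=C\C(CO[Si](C)(C)C(C)(C)C)=C\Oc1cc(C)cc(OCOC)c1C(=O)OC | intermediate
17 | racemic 6-aryloxy-5-({[tert-butyl(dimethyl)silyl]oxy}methyl)-3-methoxycyclohexa-2,4-dien-1-one | COC1=CC(=O)C(Oc2cc(C)cc(OCOC)c2C(=O)OC)C(CO[Si](C)(C)C(C)(C)C)=C1 | intermediate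
18 | methyl 2-[2-({[tert-butyl(dimethyl)silyl]oxy}methyl)-6-hydroxy-4-methoxyphenoxy]-6-(methoxymethoxy)-4-methylbenzoate | COC(=O)c1c(OCOC)cc(C)cc1Oc1c(O)cc(OC)cc1CO[Si](C)(C)C(C)(C)C | intermediate
19 | methyl 2-hydroxy-6-[2-hydroxy-6-(hydroxymethyl)-4-methoxyphenoxy]-4-methylbenzoate | COC(=O)c1c(O)cc(C)cc1Oc1c(O)cc(OC)cc1CO | intermediate
20 | vinyl palmitate | CCCCCCCCCCCCCCCC(=O)OC=C | starting material
21 | betaethrin E | CCCCCCCCCCCCCCCC(=O)OCc1cc(OC)cc(O)c1Oc1cc(C)cc(O)c1C(=O)OC | target

**Step count**
Total steps: 10.
Longest linear sequence: 8 steps (1, 3, 4, 5, 6, 8, 9, 10 from 1). The count is the same from 3 through step 2.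

**Steps most likely to fail**

**Step 8.** An acyclic vinylketene with an aryloxy group on its terminal carbon has not been taken through this cascade. Several processes could erode it:
- light-driven side reactions of the aryl enol ether chromophore;
- E/Z scrambling of the push–pull alkene, which would turn the aryloxy group inward and slow the closure;
- interception of the ketene by the phenol as it forms;
- escape of the volatile alkyne from the irradiated solution.

Fallback (from 2, back at 18): ring A is bought as an arene and the ether bond is made by nucleophilic aromatic substitution. Commercial 4-bromo-3,5-dimethylanisole is brominated at both methyl groups (NBS, AIBN, PhCF3, reflux; Wohl–Ziegler) to 2-bromo-1,3-bis(bromomethyl)-5-methoxybenzene F1. N-Methylmorpholine N-oxide in MeCN oxidises this to 2-bromo-5-methoxybenzene-1,3-dicarbaldehyde F2. The bromide, activated by two ortho formyl groups, is displaced by the phenoxide of 2 (K2CO3, DMF, 80 °C) to give the symmetric methyl 2-(2,6-diformyl-4-methoxyphenoxy)-6-(methoxymethoxy)-4-methylbenzoate F3, so no regiochemical question arises. Substoichiometric NaBH4 (THF/MeOH, −40 °C) reduces one formyl group to methyl 2-[2-formyl-6-(hydroxymethyl)-4-methoxyphenoxy]-6-(methoxymethoxy)-4-methylbenzoate F4. TBSCl/imidazole then gives methyl 2-[2-({[tert-butyl(dimethyl)silyl]oxy}methyl)-6-formyl-4-methoxyphenoxy]-6-(methoxymethoxy)-4-methylbenzoate F5. Baeyer–Villiger oxidation (mCPBA, NaHCO3, CH2Cl2) converts the remaining formyl group into methyl 2-[2-({[tert-butyl(dimethyl)silyl]oxy}methyl)-6-(formyloxy)-4-methoxyphenoxy]-6-(methoxymethoxy)-4-methylbenzoate F6. Brief K2CO3/MeOH releases the C5 phenol, which is 18.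

**Step 4.** Possible problems are slow transfer of the hydroxymethyl group from tin, protodebromination, loss of aryloxide from the alkenylpalladium intermediate, and alcohol-for-aryloxide exchange at 80 °C.

Fallback (from 3 and 2, back at 8): the CH2OH group is installed before the aryl ether and without tin. A three-component halo-aldol (β-iodo Morita–Baylis–Hillman) reaction of 3 with MgI2 and monomeric formaldehyde (CH2Cl2, 0 °C) should give (Z)-3-(hydroxymethyl)-4-iodobut-3-en-2-one F7. TBSOTf/2,6-lutidine converts it into (Z)-3-({[tert-butyl(dimethyl)silyl]oxy}methyl)-4-iodobut-3-en-2-one F8. The phenoxide of 2 (K2CO3, MeCN) then replaces the iodide by stereoconvergent addition–elimination to give 8.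

**Step 3.** Possible problems are base-induced dehydrobromination of 4 to a bromoalkynone with loss of regiocontrol, incomplete convergence of the alkene geometry, and a second addition of phenoxide.

Fallback (from 2 and 3, back at 5): the order of ether formation and halogenation is reversed. DABCO-catalysed oxa-Michael addition of 2 to 3 (CH2Cl2, rt) gives methyl 2-(methoxymethoxy)-4-methyl-6-{[(1E)-3-oxobut-1-en-1-yl]oxy}benzoate F9. Br2 at −78 °C adds anti to the enol ether to give racemic methyl 2-{[(1R*,2R*)-1,2-dibromo-3-oxobutyl]oxy}-6-(methoxymethoxy)-4-methylbenzoate F10. Et3N then removes the acidic α proton and the β bromide (bromination–dehydrobromination) to give 5. The low temperature and exactly one equivalent of bromine are meant to spare ring B.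

**Further compounds**
F1 | step 8 | 2-bromo-1,3-bis(bromomethyl)-5-methoxybenzene | COc1cc(CBr)c(Br)c(CBr)c1
F2 | step 8 | 2-bromo-5-methoxybenzene-1,3-dicarbaldehyde | COc1cc(C=O)c(Br)c(C=O)c1
F3 | step 8 | methyl 2-(2,6-diformyl-4-methoxyphenoxy)-6-(methoxymethoxy)-4-methylbenzoate | COC(=O)c1c(OCOC)cc(C)cc1Oc1c(C=O)cc(OC)cc1C=O
F4 | step 8 | methyl 2-[2-formyl-6-(hydroxymethyl)-4-methoxyphenoxy]-6-(methoxymethoxy)-4-methylbenzoate | COC(=O)c1c(OCOC)cc(C)cc1Oc1c(C=O)cc(OC)cc1CO
F5 | step 8 | methyl 2-[2-({[tert-butyl(dimethyl)silyl]oxy}methyl)-6-formyl-4-methoxyphenoxy]-6-(methoxymethoxy)-4-methylbenzoate | COC(=O)c1c(OCOC)cc(C)cc1Oc1c(C=O)cc(OC)cc1CO[Si](C)(C)C(C)(C)C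
F6 | step 8 | methyl 2-[2-({[tert-butyl(dimethyl)silyl]oxy}methyl)-6-(formyloxy)-4-methoxyphenoxy]-6-(methoxymethoxy)-4-methylbenzoate | COC(=O)c1c(OCOC)cc(C)cc1Oc1c(OC=O)cc(OC)cc1CO[Si](C)(C)C(C)(C)C
F7 | step 4 | (Z)-3-(hydroxymethyl)-4-iodobut-3-en-2-one | CC(=O)/C(CO)=C\I
F8 | step 4 | (Z)-3-({[tert-butyl(dimethyl)silyl]oxy}methyl)-4-iodobut-3-en-2-one | CC(=O)/C(CO[Si](C)(C)C(C)(C)C)=C\I
F9 | step 3 | methyl 2-(methoxymethoxy)-4-methyl-6-{[(1E)-3-oxobut-1-en-1-yl]oxy}benzoate | CC(=O)/C=C/Oc1cc(C)cc(OCOC)c1C(=O)OC
F10 | step 3 | racemic methyl 2-{[(1R*,2R*)-1,2-dibromo-3-oxobutyl]oxy}-6-(methoxymethoxy)-4-methylbenzoate (one enantiomer drawn) | CC(=O)[C@H](Br)[C@H](Br)Oc1cc(C)cc(OCOC)c1C(=O)OC
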